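**Retrosynthetic overview**
- Target diacid ⇐ its dimethyl ester; the (9Z)-enoate of the long arm ⇐ Still–Gennari olefination of a γ,δ-unsaturated aldehyde with an α-homoprenyl phosphonate.
- That aldehyde and its (5E)-trisubstituted alkene ⇐ Claisen rearrangement of the vinyl ether of an isopropenyl carbinol.
- Short arm (the CH2–CH2 bond next to the stereocentre and the furan-bearing (2Z)-enoate) ⇐ visible-light decarboxylative radical addition of a carboxylic acid to a 2-phosphonoacrylate, then olefination of 3-(furan-3-yl)propanal in the same flask.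
- Acid and carbinol ⇐ δ-lactone ⇐ acid–aldehyde ⇐ oxidative excision of C2 of (S)-(+)-carvone, which supplies the only stereocentre (it becomes R in the target by CIP re-ranking only; no bond to it is ever broken).
- Rings: none is built. The furan is bought; the only ring made is a transient δ-lactone (step 3), reopened in step 6.

Assumption: 3-(furan-3-yl)propanal is not relied on as a catalogue item and is made in one step (step 5); compounds 1, 8, 12 and 19 are catalogue compounds.

**Route**

Step 1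
Reactants: 1 (S)-(+)-carvone
Product: 2 (1S,4S,6S)-1-methyl-4-(prop-1-en-2-yl)-7-oxabicyclo[4.1.0]heptan-2-one
Conditions: 30% H2O2 (1.5 equiv), NaOH (0.2 equiv), MeOH, 0 °C
Reagents that add atoms: hydrogen peroxide, OO
Why: Weitz–Scheffer nucleophilic epoxidation attacks only the electron-poor enone C=C (the isopropenyl group is inert) and closes the epoxide anti to the ring substituent; both new centres are excised in step 2.

Step 2
Reactants: 2 (1S,4S,6S)-1-methyl-4-(prop-1-en-2-yl)-7-oxabicyclo[4.1.0]heptan-2-one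
Product: 5 (3S)-5-oxo-3-(prop-1-en-2-yl)pentanoic acid, via keto diol 3 (not isolated), via dioxo aldehyde 4 (not isolated)
Conditions: H5IO6 (2.5 equiv), THF/H2O 4:1, 0 °C → rt
Reagents that add atoms: water, O; periodic acid, OI(=O)(O)(O)(O)O
Why: Periodic acid opens the keto epoxide to the diol and then carries out two Malaprade-type cleavages (glycol, then 1,2-diketone), removing ring carbon C2 as acetic acid; the two arms end at different oxidation levels (CHO and CO2H), so the bought stereocentre stays stereogenic and untouched.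

Step 3
Reactants: 5 (3S)-5-oxo-3-(prop-1-en-2-yl)pentanoic acid
Product: 7 (4S,6RS)-4,6-di(prop-1-en-2-yl)oxan-2-one, via hydroxy acid 6 (not isolated)
Conditions: CH2=C(CH3)MgBr (2.5 equiv), THF, −78 → 0 °C; 1 M HCl; then pyridinium p-toluenesulfonate (cat.), PhH, 40 °C
Reagents that add atoms: isopropenylmagnesium bromide, C=C(C)[Mg]Br
Why: Grignard 1,2-addition in which the first equivalent turns the acid into an unreactive magnesium carboxylate and the second adds to the aldehyde, followed by acid-catalysed δ-lactonisation to a neutral, storable lactone; the new carbinol centre forms unselectively and is destroyed in step 7.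

Step 4
Reactants: 8 methyl 2-[bis(2,2,2-trifluoroethoxy)phosphoryl]acetate
Product: 11 methyl 2-[bis(2,2,2-trifluoroethoxy)phosphoryl]prop-2-enoate, via Mannich base 9 (not isolated), via methiodide 10 (not isolated)
Conditions: NaH (1.0 equiv), THF, 0 °C; [Me2N=CH2]I (1.05 equiv), 0 °C → rt; MeI (3 equiv), rt; NaHCO3, CH2Cl2/H2O, 0 °C
Reagents that add atoms: N,N-dimethylmethyleneiminium iodide, C=[N+](C)C.[I-]
Why: Mannich reaction of the phosphonate anion with the preformed iminium salt, N-methylation and E1cB loss of trimethylamine (Eschenmoser-type α-methylenation) give the 2-phosphonoacrylate without any oxyanion that could trigger a Horner–Wadsworth–Emmons fragmentation.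

Step 5
Reactants: 12 3-bromofuran
Product: 13 3-(furan-3-yl)propanal
Conditions: allyl alcohol (1.5 equiv), Pd(OAc)2 (3 mol %), Bu4NCl (1 equiv), NaHCO3 (2.5 equiv), DMF, 80 °C
Reagents that add atoms: prop-2-en-1-ol, C=CCO
Why: Jeffery-type Heck reaction in which the furylpalladium species adds to the terminal carbon of allyl alcohol and β-hydride elimination towards the carbinol gives the enol, hence the 3-arylpropanal directly.

Step 6
Reactants: 7 (4S,6RS)-4,6-di(prop-1-en-2-yl)oxan-2-one; 11 methyl 2-[bis(2,2,2-trifluoroethoxy)phosphoryl]prop-2-enoate; 13 3-(furan-3-yl)propanal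
Product: 16 methyl (2Z)-5-(furan-3-yl)-2-[(3R,5RS)-5-hydroxy-6-methyl-3-(prop-1-en-2-yl)hept-6-en-1-yl]pent-2-enoate, via potassium carboxylate 14 (not isolated), via alkyl phosphonate 15 (not isolated)
Conditions: KOH (1.0 equiv), THF/H2O, rt, evaporate; CF3CO2H (0.9 equiv), 11 (1.1 equiv), 2,4,5,6-tetra(carbazol-9-yl)isophthalonitrile (2 mol %), MeCN (0.3 M), 450 nm LEDs, 20 °C, Ar; evaporate; KN(SiMe3)2 (2.2 equiv), 18-crown-6 (4 equiv), THF, −78 °C, then 13 (1.5 equiv)
Reagents that add atoms: none
Why: Proposed new method: a decarboxylative radical conjunctive Still–Gennari olefination with 11 as linchpin. Hydroxide opens 7 to carboxylate 14; the excited organic photocatalyst oxidises the carboxylate; the primary radical left after loss of CO2 adds to the unsubstituted terminus of the doubly activated alkene of 11 (at 0.3 M this should outrun the slow cyclisation onto the hindered 1,1-disubstituted alkene); the reduced photocatalyst turns the captodative adduct radical into the phosphonate carbanion, which the acid 6/carboxylate buffer protonates at once to 15, so no anion survives to oligomerise 11; KN(SiMe3)2/18-crown-6 then regenerates the carbanion for a kinetically controlled, Z-selective olefination of 13. The stereocentre is only adjacent to the radical carbon and is not affected. Closest known chemistry: photoredox decarboxylative Giese addition to acrylates and vinylphosphonates, radical–polar crossover three-component olefination with vinylphosphonium salts, and anionic tandem Michael/Horner–Wadsworth–Emmons reactions of 2-phosphonoacrylates.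

Step 7
Reactants: 16 methyl (2Z)-5-(furan-3-yl)-2-[(3R,5RS)-5-hydroxy-6-methyl-3-(prop-1-en-2-yl)hept-6-en-1-yl]pent-2-enoate
Product: 18 methyl (2Z)-5-(furan-3-yl)-2-[(3R,5E)-6-methyl-9-oxo-3-(prop-1-en-2-yl)non-5-en-1-yl]pent-2-enoate, via allyl vinyl ether 17 (not isolated)
Conditions: BuOCH=CH2 (solvent), Pd(OCOCF3)2 (2 mol %), 4,7-diphenyl-1,10-phenanthroline (2 mol %), Et3N (0.1 equiv), 75 °C, air; evaporate; PhMe, 140 °C (sealed tube)
Reagents that add atoms: butyl vinyl ether, C=COCCCC
Why: Vinyl ether exchange catalysed by divalent palladium, then Claisen rearrangement through a chair transition state with the carbinol substituent equatorial, sets the (E)-trisubstituted alkene and delivers the γ,δ-unsaturated aldehyde directly; the carbinol centre disappears and the remote stereocentre is untouched.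

Step 8
Reactants: 8 methyl 2-[bis(2,2,2-trifluoroethoxy)phosphoryl]acetate; 19 5-bromo-2-methylpent-2-ene
Product: 20 methyl 2-[bis(2,2,2-trifluoroethoxy)phosphoryl]-6-methylhept-5-enoate
Conditions: NaH (1.0 equiv), DMSO, rt; 19 (1.2 equiv), NaI (0.1 equiv), 50 °C
Reagents that add atoms: none
Why: SN2 C-alkylation of the stabilised phosphonate anion by a primary homoallylic bromide (iodide-assisted) gives the α-homoprenyl Still–Gennari reagent.

Step 9
Reactants: 18 methyl (2Z)-5-(furan-3-yl)-2-[(3R,5E)-6-methyl-9-oxo-3-(prop-1-en-2-yl)non-5-en-1-yl]pent-2-enoate; 20 methyl 2-[bis(2,2,2-trifluoroethoxy)phosphoryl]-6-methylhept-5-enoate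
Product: 21 methyl (2Z)-5-(furan-3-yl)-2-[(3R,5E,9Z)-10-(methoxycarbonyl)-6,14-dimethyl-3-(prop-1-en-2-yl)pentadeca-5,9,13-trien-1-yl]pent-2-enoate
Conditions: 20 (1.3 equiv), KN(SiMe3)2 (1.25 equiv), 18-crown-6 (3 equiv), THF, −78 °C; then 18
Reagents that add atoms: none
Why: Still–Gennari olefination, in which the dissociated potassium phosphonate anion adds to the aldehyde and the electron-poor phosphonate collapses faster than the adduct equilibrates, gives the (Z)-2-alkyl-2-enoate.

Step 10
Reactants: 21 methyl (2Z)-5-(furan-3-yl)-2-[(3R,5E,9Z)-10-(methoxycarbonyl)-6,14-dimethyl-3-(prop-1-en-2-yl)pentadeca-5,9,13-trien-1-yl]pent-2-enoate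
Product: 22 (2Z)-2-[(3R,5E,9Z)-10-carboxy-6,14-dimethyl-3-(prop-1-en-2-yl)pentadeca-5,9,13-trien-1-yl]-5-(furan-3-yl)pent-2-enoic acid
Conditions: LiOH·H2O (10 equiv), THF/MeOH/H2O 3:1:1, 45 °C; then 1 M HCl to pH 3–4, 0 °C
Reagents that add atoms: lithium hydroxide, [Li+].[OH-]
Why: Saponification of both methyl esters under mild heating and acidification only to pH 3–4 frees the diacid without touching the furan, the alkene geometries or the stereocentre.

**Compound list**

1 | (S)-(+)-carvone, (5S)-2-methyl-5-(prop-1-en-2-yl)cyclohex-2-en-1-one | C=C(C)[C@@H]1CC(=O)C(C)=CC1 | starting material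
2 | (1S,4S,6S)-1-methyl-4-(prop-1-en-2-yl)-7-oxabicyclo[4.1.0]heptan-2-one (epoxide oxygen trans to isopropenyl) | C=C(C)[C@@H]1CC(=O)[C@@]2(C)O[C@H]2C1 | intermediate
3 | (2S,3R,5S)-2,3-dihydroxy-2-methyl-5-(prop-1-en-2-yl)cyclohexan-1-one (trans-diol; not isolated) | C=C(C)[C@@H]1CC(=O)[C@@](C)(O)[C@H](O)C1 | intermediate
4 | (3S)-5,6-dioxo-3-(prop-1-en-2-yl)heptanal (not isolated) | C=C(C)[C@@H](CC=O)CC(=O)C(C)=O | intermediate
5 | (3S)-5-oxo-3-(prop-1-en-2-yl)pentanoic acid | C=C(C)[C@@H](CC=O)CC(=O)O | intermediate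
6 | (3S,5RS)-5-hydroxy-6-methyl-3-(prop-1-en-2-yl)hept-6-enoic acid (not isolated) | C=C(C)[C@@H](CC(O)C(C)=C)CC(=O)O | intermediate
7 | (4S,6RS)-4,6-di(prop-1-en-2-yl)oxan-2-one | C=C(C)[C@@H]1CC(=O)OC(C(C)=C)C1 | intermediate
8 | methyl 2-[bis(2,2,2-trifluoroethoxy)phosphoryl]acetate | COC(=O)CP(=O)(OCC(F)(F)F)OCC(F)(F)F | starting material
9 | methyl 2-[bis(2,2,2-trifluoroethoxy)phosphoryl]-3-(dimethylamino)propanoate (racemic; not isolated) | COC(=O)C(CN(C)C)P(=O)(OCC(F)(F)F)OCC(F)(F)F | intermediate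
10 | 2-[bis(2,2,2-trifluoroethoxy)phosphoryl]-3-methoxy-N,N,N-trimethyl-3-oxopropan-1-aminium iodide (racemic; not isolated) | COC(=O)C(C[N+](C)(C)C)P(=O)(OCC(F)(F)F)OCC(F)(F)F.[I-] | intermediate
11 | methyl 2-[bis(2,2,2-trifluoroethoxy)phosphoryl]prop-2-enoate | COC(=O)C(=C)P(=O)(OCC(F)(F)F)OCC(F)(F)F | intermediate
12 | 3-bromofuran | Brc1ccoc1 | starting material
13 | 3-(furan-3-yl)propanal | O=CCCc1ccoc1 | intermediate
14 | potassium (3S,5RS)-5-hydroxy-6-methyl-3-(prop-1-en-2-yl)hept-6-enoate (not isolated) | C=C(C)[C@@H](CC(O)C(C)=C)CC(=O)[O-].[K+] | intermediate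
15 | methyl (2RS,5R,7RS)-2-[bis(2,2,2-trifluoroethoxy)phosphoryl]-7-hydroxy-8-methyl-5-(prop-1-en-2-yl)non-8-enoate (not isolated) | C=C(C)[C@@H](CC(O)C(C)=C)CCC(C(=O)OC)P(=O)(OCC(F)(F)F)OCC(F)(F)F | intermediate
16 | methyl (2Z)-5-(furan-3-yl)-2-[(3R,5RS)-5-hydroxy-6-methyl-3-(prop-1-en-2-yl)hept-6-en-1-yl]pent-2-enoate | C=C(C)[C@@H](CC(O)C(C)=C)CC/C(=C/CCc1ccoc1)C(=O)OC | intermediate
17 | methyl (2Z)-2-[(3R,5RS)-5-(ethenyloxy)-6-methyl-3-(prop-1-en-2-yl)hept-6-en-1-yl]-5-(furan-3-yl)pent-2-enoate (not isolated) | C=C(C)[C@@H](CC(OC=C)C(C)=C)CC/C(=C/CCc1ccoc1)C(=O)OC | intermediate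
18 | methyl (2Z)-5-(furan-3-yl)-2-[(3R,5E)-6-methyl-9-oxo-3-(prop-1-en-2-yl)non-5-en-1-yl]pent-2-enoate | C=C(C)[C@@H](C/C=C(\C)CCC=O)CC/C(=C/CCc1ccoc1)C(=O)OC | intermediate
19 | 5-bromo-2-methylpent-2-ene | CC(C)=CCCBr | starting material
20 | methyl 2-[bis(2,2,2-trifluoroethoxy)phosphoryl]-6-methylhept-5-enoate (racemic) | COC(=O)C(CCC=C(C)C)P(=O)(OCC(F)(F)F)OCC(F)(F)F | intermediate
21 | methyl (2Z)-5-(furan-3-yl)-2-[(3R,5E,9Z)-10-(methoxycarbonyl)-6,14-dimethyl-3-(prop-1-en-2-yl)pentadeca-5,9,13-trien-1-yl]pent-2-enoate | C=C(C)[C@@H](C/C=C(\C)CC/C=C(/CCC=C(C)C)C(=O)OC)CC/C(=C/CCc1ccoc1)C(=O)OC | intermediate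
22 | (2Z)-2-[(3R,5E,9Z)-10-carboxy-6,14-dimethyl-3-(prop-1-en-2-yl)pentadeca-5,9,13-trien-1-yl]-5-(furan-3-yl)pent-2-enoic acid (CNP0235727.1) | C=C(C)[C@@H](C/C=C(\C)CC/C=C(/CCC=C(C)C)C(=O)O)CC/C(=C/CCc1ccoc1)C(=O)O | target

**Totals**
Total step count: 10. Longest linear sequence: 7 steps (steps 1, 2, 3, 6, 7, 9, 10; 1 → 2 → 5 → 7 → 16 → 18 → 21 → 22).

**Three steps most likely to fail**

Step 6 (the proposed new step). Risks are oligomerisation of 11, cyclisation of the radical onto the nearby 1,1-disubstituted alkene, and re-lactonisation of 6 during irradiation. The fallback uses only known chemistry; it sets out from 7 and comes back to the route at 15. LiAlH4 (THF, 0 °C) reduces the lactone to (3R,5RS)-6-methyl-3-(prop-1-en-2-yl)hept-6-ene-1,5-diol F1. I2/PPh3/imidazole (CH2Cl2, 0 °C) converts only the primary alcohol, giving (5S,3RS)-7-iodo-2-methyl-5-(prop-1-en-2-yl)hept-1-en-3-ol F2. The preformed sodium salt of 8 (NaH, 1.0 equiv, DMSO, 40 °C, so that no alkoxide forms) is alkylated by F2 to give 15, here with the former lactone carbonyl carbon kept as the CH2 next to the phosphonate carbon. The second stage of step 6 (KN(SiMe3)2, 18-crown-6, THF, −78 °C, then 13) converts 15 into 16 as before.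

Step 7. Vinyl transfer to a hindered secondary allylic alcohol under palladium catalysis in the presence of a furan and several alkenes may be sluggish, and the 140 °C rearrangement is long. The fallback sets out from 16 and comes back at 18. Eschenmoser–Claisen rearrangement with CH3C(OMe)2NMe2 (xylene, 140 °C) needs no vinyl ether and no palladium, and gives methyl (2Z)-2-[(3R,5E)-9-(dimethylamino)-6-methyl-9-oxo-3-(prop-1-en-2-yl)non-5-en-1-yl]-5-(furan-3-yl)pent-2-enoate F3 with the same chair-controlled E geometry. Cp2Zr(H)Cl (1.5 equiv, THF, rt) then reduces the tertiary amide chemoselectively to aldehyde 18, leaving the methyl ester intact.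

Step 3. Grignard addition to an enolisable aldehyde that carries a free acid may give low conversion. The fallback sets out from 5 and comes back at 7. Me3SiCHN2 (PhMe/MeOH, 0 °C) gives methyl (3S)-5-oxo-3-(prop-1-en-2-yl)pentanoate F4. Nozaki–Hiyama–Kishi coupling with 2-bromopropene (CrCl2, 3 equiv; NiCl2, 1 mol %; DMF, rt) adds the isopropenyl group to the aldehyde only, giving methyl (3S,5RS)-5-hydroxy-6-methyl-3-(prop-1-en-2-yl)hept-6-enoate F5. Pyridinium p-toluenesulfonate (PhH, 60 °C) closes F5 to lactone 7 with loss of methanol.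

**Further compounds**

F1 | step 6 | (3R,5RS)-6-methyl-3-(prop-1-en-2-yl)hept-6-ene-1,5-diol | C=C(C)[C@@H](CC(O)C(C)=C)CCO
F2 | step 6 | (5S,3RS)-7-iodo-2-methyl-5-(prop-1-en-2-yl)hept-1-en-3-ol | C=C(C)[C@@H](CC(O)C(C)=C)CCI
F3 | step 7 | methyl (2Z)-2-[(3R,5E)-9-(dimethylamino)-6-methyl-9-oxo-3-(prop-1-en-2-yl)non-5-en-1-yl]-5-(furan-3-yl)pent-2-enoate | C=C(C)[C@@H](C/C=C(\C)CCC(=O)N(C)C)CC/C(=C/CCc1ccoc1)C(=O)OC
F4 | step 3 | methyl (3S)-5-oxo-3-(prop-1-en-2-yl)pentanoate | C=C(C)[C@@H](CC=O)CC(=O)OC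
F5 | step 3 | methyl (3S,5RS)-5-hydroxy-6-methyl-3-(prop-1-en-2-yl)hept-6-enoate | C=C(C)[C@@H](CC(O)C(C)=C)CC(=O)OC
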